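## Retrosynthetic overview

- The quinone is made last: Ag2O oxidation of the hydroquinone, which comes from one hydrogenation of a tri-O-benzyl macrocyclic stilbene (C=C saturation plus three O-benzyl hydrogenolyses).
- The 18-membered ring is the only ring formed in the route. It is closed by an intramolecular Wittig reaction at the CH=CH between rings C and D; all four six-membered rings are bought.
- The CH2CH2 bridge between ring A (the later quinone) and ring B comes from an intermolecular aldol addition. The dilithium enediolate of the ring B arylacetic acid (B–O–C fragment) adds to the ring A benzaldehyde (A–O–D fragment); decarboxylative dehydration and diimide reduction follow.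
- The A–O–D fragment comes from methoxyhydroquinone (benzylation, Vilsmeier formylation, Dakin oxidation, ortho-formylation, Ullmann coupling). The B–O–C fragment comes from 4-(benzyloxy)-3-hydroxybenzaldehyde (acetal, Ullmann coupling, saponification).
- Order: diaryl ethers first, then the aldol union, then the macrocycle, then the quinone oxidation state.

Assumption: the target has no stereocentre and no stereogenic double bond (it is achiral), so no configuration has to be set; the two stereocentres of the aldol adduct and all alkene geometries are transient and are erased later.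

## Route

Step 1
Reactants: 1 2-methoxybenzene-1,4-diol (methoxyhydroquinone)
Product: 2 1,4-bis(benzyloxy)-2-methoxybenzene
Conditions: BnBr (2.3 equiv), K2CO3, DMF, rt to 50 °C, N2
Reagents that add atoms: benzyl bromide, BrCc1ccccc1
Why: Williamson ether synthesis on both phenols; benzyl is chosen so that all three phenol protecting groups fall together in the final hydrogenolysis.

Step 2
Reactants: 2 1,4-bis(benzyloxy)-2-methoxybenzene
Product: 4 2,5-bis(benzyloxy)-4-methoxybenzaldehyde, via iminium salt 3 (not isolated)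
Conditions: POCl3, DMF, 0 to 70 °C; then ice/H2O
Reagents that add atoms: N,N-dimethylformamide, CN(C)C=O; water, O
Why: Vilsmeier–Haack formylation goes to the position para to OMe and ortho to OBn, the same site as in 1,2,4-trimethoxybenzene, and the iminium salt is hydrolysed on work-up.

Step 3
Reactants: 4 2,5-bis(benzyloxy)-4-methoxybenzaldehyde
Product: 6 2,5-bis(benzyloxy)-4-methoxyphenol, via aryl formate 5 (not isolated)
Conditions: mCPBA, CH2Cl2, 0 °C to rt; NaHCO3 wash; then K2CO3 (cat.), MeOH, rt, N2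
Reagents that add atoms: mCPBA, OOC(=O)c1cccc(Cl)c1
Why: Dakin-type Baeyer–Villiger oxidation, in which the ortho/para-alkoxy aryl group migrates in preference to hydrogen, followed by methanolysis of the formate.

Step 4
Reactants: 6 2,5-bis(benzyloxy)-4-methoxyphenol
Product: 8 3,6-bis(benzyloxy)-2-hydroxy-5-methoxybenzaldehyde, via salicyl alcohol 7 (not isolated)
Conditions: MgCl2, Et3N, (CH2O)n, MeCN, reflux; dilute HCl work-up
Reagents that add atoms: formaldehyde (from paraformaldehyde), C=O
Why: Magnesium-mediated ortho-formylation (Casiraghi–Skattebøl) is specific for the position ortho to OH, and only one such position is free; the hydroxymethyl intermediate is oxidised in the flask by a second formaldehyde through hydride transfer.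

Step 5
Reactants: 8 3,6-bis(benzyloxy)-2-hydroxy-5-methoxybenzaldehyde; 9 methyl 3-iodobenzoate
Product: 10 methyl 3-[3,6-bis(benzyloxy)-2-formyl-4-methoxyphenoxy]benzoate
Conditions: CuI (20 mol%), picolinic acid (40 mol%), K3PO4, DMSO, 90 °C
Reagents that add atoms: none
Why: Ullmann-type C–O coupling; the CuI/picolinic acid system is made for ortho,ortho-disubstituted phenols, and the iodide bearing a meta ester is an activated partner.

Step 6
Reactants: 11 4-(benzyloxy)-3-hydroxybenzaldehyde
Product: 12 2-(benzyloxy)-5-(1,3-dioxolan-2-yl)phenol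
Conditions: HOCH2CH2OH, p-TsOH (cat.), toluene, reflux, Dean–Stark
Reagents that add atoms: ethylene glycol, OCCO
Why: Acid-catalysed acetalisation with water removal masks the aldehyde, which would otherwise condense with the arylacetate in steps 7 and 9.

Step 7
Reactants: 12 2-(benzyloxy)-5-(1,3-dioxolan-2-yl)phenol; 13 methyl 2-(4-iodophenyl)acetate
Product: 14 methyl 2-{4-[2-(benzyloxy)-5-(1,3-dioxolan-2-yl)phenoxy]phenyl}acetate
Conditions: CuI (10 mol%), N,N-dimethylglycine (30 mol%), Cs2CO3, 1,4-dioxane, 90 °C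
Reagents that add atoms: none
Why: Ullmann diaryl ether coupling under amino-acid ligand conditions, which work at 90 °C for ortho-alkoxy phenols with unhindered aryl iodides and leave the acetal and ester intact.

Step 8
Reactants: 14 methyl 2-{4-[2-(benzyloxy)-5-(1,3-dioxolan-2-yl)phenoxy]phenyl}acetate
Product: 15 2-{4-[2-(benzyloxy)-5-(1,3-dioxolan-2-yl)phenoxy]phenyl}acetic acid
Conditions: LiOH, THF/MeOH/H2O, rt; then AcOH to pH 5, 0 °C
Reagents that add atoms: LiOH, [Li+].[OH-]
Why: Ester saponification; acidification only to pH 5 keeps the dioxolane intact.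

Step 9
Reactants: 15 2-{4-[2-(benzyloxy)-5-(1,3-dioxolan-2-yl)phenoxy]phenyl}acetic acid; 10 methyl 3-[3,6-bis(benzyloxy)-2-formyl-4-methoxyphenoxy]benzoate
Product: 17 2-{4-[2-(benzyloxy)-5-(1,3-dioxolan-2-yl)phenoxy]phenyl}-3-{3,6-bis(benzyloxy)-5-methoxy-2-[3-(methoxycarbonyl)phenoxy]phenyl}-3-hydroxypropanoic acid (racemic syn/anti mixture), via dilithium enediolate 16 (not isolated)
Conditions: LiN(i-Pr)2 (2.2 equiv), THF, −78 to 0 °C; then 10, −78 °C; AcOH quench
Reagents that add atoms: none
Why: Intermolecular aldol addition (Ivanov type) of the arylacetic acid enediolate to the non-enolisable aldehyde, which reacts far faster than the methyl benzoate at −78 °C; the two new stereocentres form unselectively and are both destroyed in step 10.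

Step 10
Reactants: 17 the β-hydroxy acid from step 9
Product: 18 methyl 3-{3,6-bis(benzyloxy)-2-[2-{4-[2-(benzyloxy)-5-(1,3-dioxolan-2-yl)phenoxy]phenyl}ethenyl]-4-methoxyphenoxy}benzoate (E/Z mixture)
Conditions: Me2NCH(OCH2CMe3)2, toluene, 80 °C
Reagents that add atoms: none
Why: Decarboxylative dehydration of a β-hydroxy acid with a DMF acetal: the activated benzylic C–O bond ionises easily next to the electron-rich ring A and CO2 is lost; the neopentyl acetal cannot esterify the acid.

Step 11
Reactants: 18 the stilbene from step 10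
Product: 19 methyl 3-{3,6-bis(benzyloxy)-2-[2-{4-[2-(benzyloxy)-5-(1,3-dioxolan-2-yl)phenoxy]phenyl}ethyl]-4-methoxyphenoxy}benzoate
Conditions: 2-nitrobenzenesulfonylhydrazide (excess, in portions), Et3N, CH2Cl2, rt
Reagents that add atoms: none
Why: Diimide reduction saturates only the C=C bond under anhydrous basic conditions, so benzyl ethers, acetal and ester survive and the tether is flexible for ring closure.

Step 12
Reactants: 19 the bibenzyl ester from step 11
Product: 20 {3-[3,6-bis(benzyloxy)-2-(2-{4-[2-(benzyloxy)-5-(1,3-dioxolan-2-yl)phenoxy]phenyl}ethyl)-4-methoxyphenoxy]phenyl}methanol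
Conditions: LiAlH4, THF, 0 °C; aqueous work-up
Reagents that add atoms: none
Why: Hydride reduction of the methyl benzoate to the benzylic alcohol; acetal and ethers are inert.

Step 13
Reactants: 20 the benzylic alcohol from step 12
Product: 22 {3-[3,6-bis(benzyloxy)-2-(2-{4-[2-(benzyloxy)-5-formylphenoxy]phenyl}ethyl)-4-methoxyphenoxy]benzyl}triphenylphosphonium bromide, via acetal phosphonium bromide 21 (not isolated)
Conditions: PPh3·HBr, MeCN, reflux; then 1 M aq. HCl, THF, rt
Reagents that add atoms: triphenylphosphine hydrobromide, [Br-].[PH+](c1ccccc1)(c1ccccc1)c1ccccc1; water, O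
Why: The benzylic alcohol is converted directly into the phosphonium salt (SN1/SN2 substitution via the bromide), and the dioxolane is then hydrolysed by mild aqueous acid.

Step 14
Reactants: 22 the formyl phosphonium bromide from step 13
Product: 24 tri-O-benzyl macrocyclic stilbene (18-membered ring; CH=CH between rings C and D; E/Z mixture), via phosphonium ylide 23 (not isolated)
Conditions: NaOMe, CH2Cl2/MeOH, rt, slow addition of 22 (high dilution, about 1 mM)
Reagents that add atoms: none
Why: Intramolecular Wittig macrocyclisation of a semi-stabilised benzylic ylide onto an unhindered aryl aldehyde; alkene geometry does not matter because the bond is hydrogenated next.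

Step 15
Reactants: 24 the macrocyclic stilbene from step 14
Product: 26 the target, via hydroquinone 25 (not isolated)
Conditions: H2 (1 atm), Pd/C, EtOAc/MeOH, rt; filter under N2; then Ag2O, Na2SO4, Et2O, rt
Reagents that add atoms: none
Why: Catalytic hydrogenation saturates the stilbene and hydrogenolyses the three benzyl ethers; Ag2O then dehydrogenates only the hydroquinone to the para-quinone and leaves the ring C monophenol untouched.

## Compound list

1 | 2-methoxybenzene-1,4-diol (methoxyhydroquinone) | COc1cc(O)ccc1O | starting material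
2 | 1,4-bis(benzyloxy)-2-methoxybenzene | COc1cc(OCc2ccccc2)ccc1OCc1ccccc1 | intermediate
3 | [2,5-bis(benzyloxy)-4-methoxybenzylidene]dimethyliminium dichlorophosphate | C[N+](C)=Cc1cc(OCc2ccccc2)c(OC)cc1OCc1ccccc1.[O-]P(=O)(Cl)Cl | intermediate
4 | 2,5-bis(benzyloxy)-4-methoxybenzaldehyde | O=Cc1cc(OCc2ccccc2)c(OC)cc1OCc1ccccc1 | intermediate
5 | 2,5-bis(benzyloxy)-4-methoxyphenyl formate | O=COc1cc(OCc2ccccc2)c(OC)cc1OCc1ccccc1 | intermediate
6 | 2,5-bis(benzyloxy)-4-methoxyphenol | Oc1cc(OCc2ccccc2)c(OC)cc1OCc1ccccc1 | intermediate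
7 | 3,6-bis(benzyloxy)-2-(hydroxymethyl)-4-methoxyphenol (present as its magnesium salt) | OCc1c(O)c(OCc2ccccc2)cc(OC)c1OCc1ccccc1 | intermediate
8 | 3,6-bis(benzyloxy)-2-hydroxy-5-methoxybenzaldehyde | O=Cc1c(O)c(OCc2ccccc2)cc(OC)c1OCc1ccccc1 | intermediate
9 | methyl 3-iodobenzoate | COC(=O)c1cccc(I)c1 | starting material
10 | methyl 3-[3,6-bis(benzyloxy)-2-formyl-4-methoxyphenoxy]benzoate | COC(=O)c1cccc(c1)Oc1c(C=O)c(OCc2ccccc2)c(OC)cc1OCc1ccccc1 | intermediate
11 | 4-(benzyloxy)-3-hydroxybenzaldehyde | O=Cc1ccc(OCc2ccccc2)c(O)c1 | starting material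
12 | 2-(benzyloxy)-5-(1,3-dioxolan-2-yl)phenol | Oc1cc(ccc1OCc1ccccc1)C1OCCO1 | intermediate
13 | methyl 2-(4-iodophenyl)acetate | COC(=O)Cc1ccc(I)cc1 | starting material
14 | methyl 2-{4-[2-(benzyloxy)-5-(1,3-dioxolan-2-yl)phenoxy]phenyl}acetate | COC(=O)Cc1ccc(cc1)Oc1cc(ccc1OCc1ccccc1)C1OCCO1 | intermediate
15 | 2-{4-[2-(benzyloxy)-5-(1,3-dioxolan-2-yl)phenoxy]phenyl}acetic acid | OC(=O)Cc1ccc(cc1)Oc1cc(ccc1OCc1ccccc1)C1OCCO1 | intermediate
16 | dilithium enediolate of 15 | [Li+].[Li+].[O-]C([O-])=Cc1ccc(cc1)Oc1cc(ccc1OCc1ccccc1)C1OCCO1 | intermediate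
17 | 2-{4-[2-(benzyloxy)-5-(1,3-dioxolan-2-yl)phenoxy]phenyl}-3-{3,6-bis(benzyloxy)-5-methoxy-2-[3-(methoxycarbonyl)phenoxy]phenyl}-3-hydroxypropanoic acid (racemic syn/anti mixture) | OC(=O)C(c1ccc(cc1)Oc1cc(ccc1OCc1ccccc1)C1OCCO1)C(O)c1c(OCc2ccccc2)c(OC)cc(OCc2ccccc2)c1Oc1cccc(c1)C(=O)OC | intermediate
18 | methyl 3-{3,6-bis(benzyloxy)-2-[2-{4-[2-(benzyloxy)-5-(1,3-dioxolan-2-yl)phenoxy]phenyl}ethenyl]-4-methoxyphenoxy}benzoate (E/Z mixture) | COC(=O)c1cccc(c1)Oc1c(C=Cc2ccc(cc2)Oc2cc(ccc2OCc2ccccc2)C2OCCO2)c(OCc2ccccc2)c(OC)cc1OCc1ccccc1 | intermediate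
19 | methyl 3-{3,6-bis(benzyloxy)-2-[2-{4-[2-(benzyloxy)-5-(1,3-dioxolan-2-yl)phenoxy]phenyl}ethyl]-4-methoxyphenoxy}benzoate | COC(=O)c1cccc(c1)Oc1c(CCc2ccc(cc2)Oc2cc(ccc2OCc2ccccc2)C2OCCO2)c(OCc2ccccc2)c(OC)cc1OCc1ccccc1 | intermediate
20 | {3-[3,6-bis(benzyloxy)-2-(2-{4-[2-(benzyloxy)-5-(1,3-dioxolan-2-yl)phenoxy]phenyl}ethyl)-4-methoxyphenoxy]phenyl}methanol | OCc1cccc(c1)Oc1c(CCc2ccc(cc2)Oc2cc(ccc2OCc2ccccc2)C2OCCO2)c(OCc2ccccc2)c(OC)cc1OCc1ccccc1 | intermediate
21 | {3-[3,6-bis(benzyloxy)-2-(2-{4-[2-(benzyloxy)-5-(1,3-dioxolan-2-yl)phenoxy]phenyl}ethyl)-4-methoxyphenoxy]benzyl}triphenylphosphonium bromide | [Br-].c1ccccc1[P+](c1ccccc1)(c1ccccc1)Cc1cccc(c1)Oc1c(CCc2ccc(cc2)Oc2cc(ccc2OCc2ccccc2)C2OCCO2)c(OCc2ccccc2)c(OC)cc1OCc1ccccc1 | intermediate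
22 | {3-[3,6-bis(benzyloxy)-2-(2-{4-[2-(benzyloxy)-5-formylphenoxy]phenyl}ethyl)-4-methoxyphenoxy]benzyl}triphenylphosphonium bromide | [Br-].c1ccccc1[P+](c1ccccc1)(c1ccccc1)Cc1cccc(c1)Oc1c(CCc2ccc(cc2)Oc2cc(C=O)ccc2OCc2ccccc2)c(OCc2ccccc2)c(OC)cc1OCc1ccccc1 | intermediate
23 | ylide of 22 ({3-[…]benzylidene}triphenylphosphorane) | c1ccccc1P(c1ccccc1)(c1ccccc1)=Cc1cccc(c1)Oc1c(CCc2ccc(cc2)Oc2cc(C=O)ccc2OCc2ccccc2)c(OCc2ccccc2)c(OC)cc1OCc1ccccc1 | intermediate
24 | tri-O-benzyl macrocyclic stilbene (18-membered ring; ring A as 1,4-bis(benzyloxy)-2-methoxy arene, ring C O-benzyl, CH=CH between rings C and D; E/Z mixture) | COc1cc(OCc2ccccc2)c3c(CCc4ccc(cc4)Oc5cc(ccc5OCc6ccccc6)C=Cc7cccc(c7)O3)c1OCc8ccccc8 | intermediate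
25 | hydroquinone of the target (ring A as 2-methoxybenzene-1,4-diol, both bridges saturated, ring C phenol free) | COc1cc(O)c2c(CCc3ccc(cc3)Oc4cc(ccc4O)CCc5cccc(c5)O2)c1O | intermediate
26 | CNP0332646.0 (achiral) | COC1=CC(=O)C2=C(CCc3ccc(cc3)Oc3cc(ccc3O)CCc3cccc(c3)O2)C1=O | target

## Step count and risks

Total step count: 15.
Longest linear sequence: 12 steps (steps 1–5, then 9–15, from compound 1).

Three steps most likely to fail:

Step 5, the Ullmann arylation of salicylaldehyde 8. The phenol is flanked on both sides and hydrogen-bonded to the aldehyde, so the copper coupling may be slow. The fallback is a metal-free arylation with a diaryliodonium salt and sets out from compound 9. Methyl 3-iodobenzoate is oxidised with mCPBA and TsOH·H2O in MeCN, and 1,3,5-trimethoxybenzene is added to give [3-(methoxycarbonyl)phenyl](2,4,6-trimethoxyphenyl)iodonium tosylate F1. Phenol 8 is then stirred with K2CO3 and F1 in toluene at 50 °C. The trimethoxyphenyl group stays on iodine and the ester-bearing aryl is transferred to oxygen, so the sequence comes back to the route at compound 10.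

Step 9, the aldol addition to the hindered, electron-rich aldehyde 10. The adduct may revert, or the enediolate may attack the benzoate. The fallback is a Perkin-type aldol condensation, which sets out from compounds 15 and 10. They are heated in Ac2O/Et3N at 110–120 °C, where the aldol adduct is acetylated and eliminated irreversibly. This gives (2E)-2-{4-[2-(benzyloxy)-5-(1,3-dioxolan-2-yl)phenoxy]phenyl}-3-{3,6-bis(benzyloxy)-5-methoxy-2-[3-(methoxycarbonyl)phenoxy]phenyl}prop-2-enoic acid F2 after mild NaHCO3 hydrolysis of the mixed anhydride. Protodecarboxylation with Cu powder in quinoline at about 200 °C then gives the stilbene, so the sequence comes back at compound 18 and bypasses compound 17 and step 10.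

Step 14, the Wittig macrocyclisation. Oligomerisation may win over 18-membered ring closure. The fallback is a McMurry macrocyclisation and sets out from compound 20. MnO2 in CH2Cl2 oxidises the benzylic alcohol to 3-[3,6-bis(benzyloxy)-2-(2-{4-[2-(benzyloxy)-5-(1,3-dioxolan-2-yl)phenoxy]phenyl}ethyl)-4-methoxyphenoxy]benzaldehyde F3. Treatment with 1 M aq. HCl in THF removes the acetal and gives the dialdehyde 3-[3,6-bis(benzyloxy)-2-(2-{4-[2-(benzyloxy)-5-formylphenoxy]phenyl}ethyl)-4-methoxyphenoxy]benzaldehyde F4. Slow addition of F4 to the TiCl4/Zn reagent with pyridine in refluxing THF couples the two aldehydes reductively, and the sequence comes back at compound 24.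

## Further compounds

F1 | step 5 | [3-(methoxycarbonyl)phenyl](2,4,6-trimethoxyphenyl)iodonium tosylate | COC(=O)c1cccc(c1)[I+]c1c(OC)cc(OC)cc1OC.Cc1ccc(cc1)S(=O)(=O)[O-]
F2 | step 9 | (2E)-2-{4-[2-(benzyloxy)-5-(1,3-dioxolan-2-yl)phenoxy]phenyl}-3-{3,6-bis(benzyloxy)-5-methoxy-2-[3-(methoxycarbonyl)phenoxy]phenyl}prop-2-enoic acid | OC(=O)/C(c1ccc(cc1)Oc1cc(ccc1OCc1ccccc1)C1OCCO1)=C/c1c(OCc2ccccc2)c(OC)cc(OCc2ccccc2)c1Oc1cccc(c1)C(=O)OC
F3 | step 14 | 3-[3,6-bis(benzyloxy)-2-(2-{4-[2-(benzyloxy)-5-(1,3-dioxolan-2-yl)phenoxy]phenyl}ethyl)-4-methoxyphenoxy]benzaldehyde | O=Cc1cccc(c1)Oc1c(CCc2ccc(cc2)Oc2cc(ccc2OCc2ccccc2)C2OCCO2)c(OCc2ccccc2)c(OC)cc1OCc1ccccc1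
F4 | step 14 | 3-[3,6-bis(benzyloxy)-2-(2-{4-[2-(benzyloxy)-5-formylphenoxy]phenyl}ethyl)-4-methoxyphenoxy]benzaldehyde | O=Cc1cccc(c1)Oc1c(CCc2ccc(cc2)Oc2cc(C=O)ccc2OCc2ccccc2)c(OCc2ccccc2)c(OC)cc1OCc1ccccc1
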